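Everything rests on disconnecting the cyclopentane at C4–C5 (daucane numbering). C1, the quaternary carbon, is flanked by C5 and C10 in the seven-membered ring, so in a desymmetrised 2,2-disubstituted cycloheptane-1,3-dione the C5 carbonyl has α-hydrogens only at C6 and furnishes a single C5 alkenyl iodide. Nickel/chromium-mediated addition of that iodide to the tethered C4 isopropyl ketone closes the five-membered ring, makes the C4–C5 bond and sets the C4 carbinol in one operation. The precursor is a cycloheptenyl iodide bearing the C1 methyl, a C10 silyl ether and a 4-methyl-3-oxopentyl chain. Hydroboration of C5=C6, a C10-to-C8 carbonyl transposition, osmylation and methylenation finish the target.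

Key step: step 8

Remark on numbering: daucane numbering is used throughout (C1 methyl-bearing quaternary carbon, C4 isopropyl carbinol, C5 ring-fusion carbon, C6 acyloxy carbon, C8 methylidene carbon, C9 and C10 diol carbons); β is the face of the C1 methyl, α the opposite face.

Assumption: in step 3 the (S)-oxazaborolidine is taken to treat the quaternary carbon as the large group, as it does with tert-alkyl ketones, and thus to give the (R)-carbinol; should a test reduction show the opposite sense, the (R)-catalyst is used.

**Step 1**
Reactants: 1 cycloheptane-1,3-dione; 2 iodomethane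
Product: 3 2-methylcycloheptane-1,3-dione
Conditions: MeI (1.1 equiv), K2CO3, acetone, 56 °C
Reagents that add atoms: iodomethane (2), CI
Why: Alkylation of the stabilised 1,3-dione enolate at carbon (enolate C-alkylation) with only a slight excess of iodomethane; the mild carbonate base avoids retro-Claisen cleavage of the ring.

**Step 2**
Reactants: 3 2-methylcycloheptane-1,3-dione; 4 methyl acrylate
Product: 5 methyl 3-(1-methyl-2,7-dioxocycloheptyl)propanoate
Conditions: methyl acrylate, DBU (1,8-diazabicyclo[5.4.0]undec-7-ene, 0.1 equiv), MeCN, rt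
Reagents that add atoms: methyl acrylate (4), C=CC(=O)OC
Why: Base-catalysed Michael addition of the 2-methyl-1,3-dione to the acrylate creates the still achiral quaternary carbon (the future C1) between the two carbonyls that become C5 and C10.

**Step 3**
Reactants: 5 methyl 3-(1-methyl-2,7-dioxocycloheptyl)propanoate
Product: 6 methyl 3-[(1R,2R)-2-hydroxy-1-methyl-7-oxocycloheptyl]propanoate (hydroxyl trans to the methyl)
Conditions: (S)-1-methyl-3,3-diphenyltetrahydro-1H,3H-pyrrolo[1,2-c][1,3,2]oxazaborole (0.2 equiv), catecholborane (1.2 equiv), toluene, −78 to −40 °C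
Reagents that add atoms: none
Why: Corey–Bakshi–Shibata reduction, known as a desymmetrisation of 2,2-disubstituted cyclic 1,3-diones: the catalyst–borane complex takes one of the two enantiotopic carbonyls with the quaternary carbon as the large group and delivers hydride across the ring face that carries the small methyl, so C10 (R) and C1 (R) are set together with the hydroxyl trans to the methyl, catecholborane leaving the ester untouched; the minor hydroxyl/methyl-cis diastereomer is removed by chromatography here, because it would reappear as the enantiomer once C10 is oxidised.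

**Step 4**
Reactants: 6 hydroxy keto ester
Product: 7 3-[(1R,2R)-2-hydroxy-1-methyl-7-oxocycloheptyl]-N-methoxy-N-methylpropanamide
Conditions: MeNH(OMe)·HCl, AlMe3, CH2Cl2, 0 °C to rt
Reagents that add atoms: N,O-dimethylhydroxylamine hydrochloride, CNOC.Cl
Why: Aluminium amide aminolysis of the ester (Weinreb amide formation) leaves the hindered ketone alone, and the amide, unlike the ester, should withstand hydrazine in step 6 and later take up only one equivalent of Grignard reagent.

**Step 5**
Reactants: 7 hydroxy Weinreb amide
Product: 8 3-[(1R,2R)-2-(tert-butyldimethylsilyloxy)-1-methyl-7-oxocycloheptyl]-N-methoxy-N-methylpropanamide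
Conditions: TBSOTf, 2,6-lutidine, CH2Cl2, −78 to 0 °C
Reagents that add atoms: tert-butyldimethylsilyl triflate, CC(C)(C)[Si](C)(C)OS(=O)(=O)C(F)(F)F
Why: Silylation of the hindered secondary alcohol with the silyl triflate, carried out directly on crude 7; the ether blocks lactonisation, retro-aldol opening of the β-hydroxy ketone and, later, hemiketal formation with the C4 ketone.

**Step 6**
Reactants: 8 silyloxy keto Weinreb amide
Product: 10 3-[(1R,7R)-7-(tert-butyldimethylsilyloxy)-2-iodo-1-methylcyclohept-2-en-1-yl]-N-methoxy-N-methylpropanamide, via ring hydrazone 9 (not isolated)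
Conditions: N2H4·H2O, Et3N, EtOH, 80 °C; volatiles removed; then I2, 1,1,3,3-tetramethylguanidine, THF, 0 °C to rt
Reagents that add atoms: iodine, II; hydrazine hydrate, NN.O (nitrogen only in intermediate 9)
Why: Barton vinyl iodide synthesis: the hydrazone is iodinated, loses nitrogen and then a proton, and because C1 is quaternary that proton can only come from C6, so the C5=C6 iodide should form as a single regioisomer while amide and silyl ether stay intact.

**Step 7**
Reactants: 10 alkenyl iodide Weinreb amide; 11 isopropylmagnesium chloride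
Product: 12 1-[(1R,7R)-7-(tert-butyldimethylsilyloxy)-2-iodo-1-methylcyclohept-2-en-1-yl]-4-methylpentan-3-one
Conditions: iPrMgCl (2 equiv), THF, −20 to 0 °C
Reagents that add atoms: isopropylmagnesium chloride (11), CC(C)[Mg]Cl
Why: Grignard addition to the Weinreb amide stops at the chelated tetrahedral intermediate, which gives the isopropyl ketone on work-up, and the unactivated alkenyl iodide should not undergo iodine–magnesium exchange at this temperature.

**Step 8**
Reactants: 12 cycloheptenyl iodide carrying the 4-methyl-3-oxopentyl chain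
Product: 13 10α-(tert-butyldimethylsilyloxy)-4α-isopropyl-1β-methylbicyclo[5.3.0]dec-5-en-4β-ol
Conditions: CrCl2 (6 equiv), NiCl2 (0.05 equiv), degassed DMF, rt to 50 °C
Reagents that add atoms: none
Why: Zerovalent nickel, formed from NiCl2 by CrCl2, inserts into the C5–I bond and transmetallation to trivalent chromium gives an alkenylchromium species that adds to the chromium-activated C4 ketone, the chromium alkoxide being hydrolysed on work-up. The closest known reaction type is the intramolecular Nozaki–Hiyama–Kishi alkenyl halide–carbonyl coupling, well established for aldehydes and used, less often, with ketone acceptors. The five-membered ring C1–C2–C3–C4–C5 closes in the 5-exo-trig mode at the carbonyl carbon, the C5=C6 bond staying endocyclic in the seven-membered ring. The new stereocentre C4 is controlled by the C1 stereocentre: in the envelope-like transition state the C1 methyl is pseudo-axial on the β face, so the isopropyl group turns pseudo-equatorial (α) to avoid a 1,3-contact with it and the chromium-bound oxygen ends up β, cis to the methyl. The step needs this diastereoselectivity and carbonyl addition in preference to protodeiodination; both are served by the two-carbon tether, which holds the ketone next to C5, and by the non-basic organochromium reagent, which leaves the enolisable ketone and the silyl ether untouched.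

**Step 9**
Reactants: 13 bicyclic allylic alcohol
Product: 15 10α-(tert-butyldimethylsilyloxy)-4α-isopropyl-1β-methyl-5α-H-bicyclo[5.3.0]decane-4β,6α-diol, via C6 alkylborane 14 (not isolated)
Conditions: BH3·THF (4 equiv), THF, 0 °C to rt; then NaOH, H2O2, H2O, 0 °C to rt
Reagents that add atoms: hydrogen peroxide, OO; borane–tetrahydrofuran, B.C1CCOC1 (boron only in intermediate 14)
Why: Syn hydroboration–oxidation: boron adds to the less substituted C6 and hydrogen to C5 from the α face, opposite the pseudo-axial C1 methyl and the C4 oxygen (bound as a borate), as in the α-face hydroboration of steroidal C5=C6 alkenes, so H5 and O6 should both be α (trans ring fusion), and the oxidation replaces boron by hydroxyl with retention.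

**Step 10**
Reactants: 15 4β,6α-diol; 16 3-methylbutanoic anhydride
Product: 17 6α-(3-methylbutanoyloxy) derivative of 15 (4β-OH free, 10α-silyl ether)
Conditions: 3-methylbutanoic anhydride, 4-(dimethylamino)pyridine, Et3N, CH2Cl2, rt
Reagents that add atoms: 3-methylbutanoic anhydride (16), CC(C)CC(=O)OC(=O)CC(C)C
Why: Esterification by nucleophilic catalysis, the acylpyridinium transferring the acyl group to the secondary C6 hydroxyl while the tertiary C4 hydroxyl is too hindered to react.

**Step 11**
Reactants: 17 ester silyl ether
Product: 18 4α-isopropyl-1β-methyl-6α-(3-methylbutanoyloxy)-5α-H-bicyclo[5.3.0]decane-4β,10α-diol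
Conditions: HF·pyridine, pyridine, THF, 0 °C to rt
Reagents that add atoms: none
Why: Fluoride-induced cleavage of the silicon–oxygen bond (desilylation) frees the C10 hydroxyl under buffered, weakly acidic conditions that spare the ester and the tertiary alcohol.

**Step 12**
Reactants: 18 C10 alcohol
Product: 20 4β-hydroxy-4α-isopropyl-1β-methyl-6α-(3-methylbutanoyloxy)-5α-H-bicyclo[5.3.0]dec-8-en-10-one, via C10 ketone 19 (not isolated)
Conditions: IBX (2-iodoxybenzoic acid, 3 equiv), DMSO, rt then 70 °C
Reagents that add atoms: none
Why: IBX oxidises the secondary alcohol to ketone 19 at room temperature and, on warming, dehydrogenates it through its enol (IBX dehydrogenation of ketones) toward C9–C8, the only enolisable side because C1 is quaternary; the C10 stereocentre, having served to set C1, is given up here.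

**Step 13**
Reactants: 20 C8=C9 enone
Product: 21 8α,9α-epoxy-10-ketone
Conditions: t-BuOOH (in decane), DBU, CH2Cl2, 0 °C to rt
Reagents that add atoms: tert-butyl hydroperoxide, CC(C)(C)OO
Why: Weitz–Scheffer nucleophilic epoxidation: conjugate addition of the hydroperoxide anion at C8 and ring closure give the epoxy ketone under anhydrous, weakly basic conditions that spare the ester; the epoxide face (α expected, drawn so) is of no consequence because C9 becomes sp2 in step 14 and C8 in step 15.

**Step 14**
Reactants: 21 epoxy ketone
Product: 22 4β,8α-dihydroxy-4α-isopropyl-1β-methyl-6α-(3-methylbutanoyloxy)-5α-H-bicyclo[5.3.0]dec-9-ene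
Conditions: N2H4·H2O, AcOH (cat.), MeOH, 0 °C to rt
Reagents that add atoms: none
Why: Wharton transposition: the epoxy hydrazone opens to a vinyl diazene that loses nitrogen, which moves the oxygen function from C10 to C8 and places the double bond at C9=C10 without breaking the C8–O bond.

**Step 15**
Reactants: 22 allylic alcohol
Product: 23 4β-hydroxy-4α-isopropyl-1β-methyl-6α-(3-methylbutanoyloxy)-5α-H-bicyclo[5.3.0]dec-9-en-8-one
Conditions: Dess–Martin periodinane, pyridine, CH2Cl2, rt
Reagents that add atoms: none
Why: Dess–Martin oxidation of the allylic alcohol gives the C9=C10 enone under non-basic conditions, which matter because the C6 ester is now β to a carbonyl group and would be eliminated by base.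

**Step 16**
Reactants: 23 C9=C10 enone
Product: 24 4β,9α,10α-trihydroxy-4α-isopropyl-1β-methyl-6α-(3-methylbutanoyloxy)-5α-H-bicyclo[5.3.0]decan-8-one
Conditions: OsO4 (0.05 equiv), N-methylmorpholine N-oxide, citric acid, t-BuOH/H2O, rt
Reagents that add atoms: N-methylmorpholine N-oxide, C[N+]1([O-])CCOCC1; water, O; the oxygen atoms are passed on by osmium tetroxide, O=[Os](=O)(=O)=O
Why: Upjohn dihydroxylation: OsO4 adds suprafacially to the enone double bond from the α face, opposite the pseudo-axial C1 methyl next to C10, and so should set C9 and C10 with both hydroxyls α; citric acid speeds turnover with the electron-poor alkene and keeps the medium non-basic.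

**Step 17**
Reactants: 24 dihydroxy ketone
Product: 25 9α,10α-O-isopropylidene derivative of 24 (acetonide ketone)
Conditions: Me2C(OMe)2, pyridinium p-toluenesulfonate, CH2Cl2, rt
Reagents that add atoms: 2,2-dimethoxypropane, COC(C)(C)OC
Why: Acid-catalysed transacetalisation ties the cis-diol into an acetonide, which removes the free α- and β-hydroxy ketone functions that could undergo ketol shift or retro-aldol cleavage during methylenation.

**Step 18**
Reactants: 25 acetonide ketone; 26 dibromomethane
Product: 27 8-methylidene acetonide (9α,10α-O-isopropylidene derivative of the target)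
Conditions: Zn, CH2Br2, TiCl4, THF/CH2Cl2, 0 °C to rt
Reagents that add atoms: dibromomethane (26), BrCBr
Why: Takai–Lombardo methylenation: the non-basic zinc/titanium methylene reagent converts the ketone into the exocyclic alkene without enolisation, so neither β-elimination of the C6 ester nor epimerisation at C9 should occur, and esters are not attacked.

**Step 19**
Reactants: 27 8-methylidene acetonide
Product: 28 target, (1S,4R,5S,6S,9R,10S)-4,9,10-trihydroxy-4-isopropyl-1-methyl-8-methylidenebicyclo[5.3.0]decan-6-yl 3-methylbutanoate (daucane locants)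
Conditions: AcOH/H2O (4:1), 40 °C
Reagents that add atoms: none
Why: Mild acid-catalysed acetal hydrolysis releases the 9,10-diol without ionising the tertiary C4 or allylic C9 hydroxyl and without hydrolysing or shifting the ester.

**Compound list**

1 | cycloheptane-1,3-dione | O=C1CCCCC(=O)C1 | starting material
2 | iodomethane | CI | starting material
3 | 2-methylcycloheptane-1,3-dione | CC1C(=O)CCCCC1=O | intermediate
4 | methyl acrylate | C=CC(=O)OC | starting material
5 | methyl 3-(1-methyl-2,7-dioxocycloheptyl)propanoate | COC(=O)CCC1(C)C(=O)CCCCC1=O | intermediate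
6 | methyl 3-[(1R,2R)-2-hydroxy-1-methyl-7-oxocycloheptyl]propanoate | COC(=O)CC[C@]1(C)[C@H](O)CCCCC1=O | intermediate
7 | 3-[(1R,2R)-2-hydroxy-1-methyl-7-oxocycloheptyl]-N-methoxy-N-methylpropanamide | CON(C)C(=O)CC[C@]1(C)[C@H](O)CCCCC1=O | intermediate
8 | 3-[(1R,2R)-2-(tert-butyldimethylsilyloxy)-1-methyl-7-oxocycloheptyl]-N-methoxy-N-methylpropanamide | CON(C)C(=O)CC[C@]1(C)[C@H](O[Si](C)(C)C(C)(C)C)CCCCC1=O | intermediate
9 | hydrazone of 8 at the ring ketone (stereocentres unchanged) | CON(C)C(=O)CC[C@]1(C)[C@H](O[Si](C)(C)C(C)(C)C)CCCCC1=NN | intermediate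
10 | 3-[(1R,7R)-7-(tert-butyldimethylsilyloxy)-2-iodo-1-methylcyclohept-2-en-1-yl]-N-methoxy-N-methylpropanamide | CON(C)C(=O)CC[C@]1(C)[C@H](O[Si](C)(C)C(C)(C)C)CCCC=C1I | intermediate
11 | isopropylmagnesium chloride | CC(C)[Mg]Cl | starting material
12 | 1-[(1R,7R)-7-(tert-butyldimethylsilyloxy)-2-iodo-1-methylcyclohept-2-en-1-yl]-4-methylpentan-3-one (key-step precursor) | CC(C)C(=O)CC[C@]1(C)[C@H](O[Si](C)(C)C(C)(C)C)CCCC=C1I | intermediate
13 | 10α-(tert-butyldimethylsilyloxy)-4α-isopropyl-1β-methylbicyclo[5.3.0]dec-5-en-4β-ol (key-step product) | C1=C2[C@](C)(CC[C@@]2(O)C(C)C)[C@H](O[Si](C)(C)C(C)(C)C)CCC1 | intermediate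
14 | 6α-dihydroboryl adduct of 13, H5 α, C4 oxygen as O-boryl | C1C[C@H](B)[C@@H]2[C@](C)(CC[C@@]2(OB)C(C)C)[C@H](O[Si](C)(C)C(C)(C)C)C1 | intermediate
15 | 10α-(tert-butyldimethylsilyloxy)-4α-isopropyl-1β-methyl-5α-H-bicyclo[5.3.0]decane-4β,6α-diol | C1C[C@H](O)[C@@H]2[C@](C)(CC[C@@]2(O)C(C)C)[C@H](O[Si](C)(C)C(C)(C)C)C1 | intermediate
16 | 3-methylbutanoic anhydride | CC(C)CC(=O)OC(=O)CC(C)C | starting material
17 | 6α-(3-methylbutanoyloxy) derivative of 15 | C1C[C@H](OC(=O)CC(C)C)[C@@H]2[C@](C)(CC[C@@]2(O)C(C)C)[C@H](O[Si](C)(C)C(C)(C)C)C1 | intermediate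
18 | 4β,10α-diol 6α-(3-methylbutanoate) | C1C[C@H](OC(=O)CC(C)C)[C@@H]2[C@](C)(CC[C@@]2(O)C(C)C)[C@H](O)C1 | intermediate
19 | 10-ketone, 4β-hydroxy, 6α-(3-methylbutanoate) | C1C[C@H](OC(=O)CC(C)C)[C@@H]2[C@](C)(CC[C@@]2(O)C(C)C)C(=O)C1 | intermediate
20 | 8-en-10-one, 4β-hydroxy, 6α-(3-methylbutanoate) | C1=CC[C@H](OC(=O)CC(C)C)[C@@H]2[C@](C)(CC[C@@]2(O)C(C)C)C1=O | intermediate
21 | 8α,9α-epoxy-10-one, 4β-hydroxy, 6α-(3-methylbutanoate) | [C@@H]13C[C@H](OC(=O)CC(C)C)[C@@H]2[C@](C)(CC[C@@]2(O)C(C)C)C(=O)[C@@H]1O3 | intermediate
22 | 9-ene-4β,8α-diol 6α-(3-methylbutanoate) | O[C@@H]1C[C@H](OC(=O)CC(C)C)[C@@H]2[C@](C)(CC[C@@]2(O)C(C)C)C=C1 | intermediate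
23 | 9-en-8-one, 4β-hydroxy, 6α-(3-methylbutanoate) | O=C1C[C@H](OC(=O)CC(C)C)[C@@H]2[C@](C)(CC[C@@]2(O)C(C)C)C=C1 | intermediate
24 | 4β,9α,10α-trihydroxy-8-one 6α-(3-methylbutanoate) | O=C1C[C@H](OC(=O)CC(C)C)[C@@H]2[C@](C)(CC[C@@]2(O)C(C)C)[C@H](O)[C@@H]1O | intermediate
25 | 9α,10α-O-isopropylidene derivative of 24 | O=C1C[C@H](OC(=O)CC(C)C)[C@@H]2[C@](C)(CC[C@@]2(O)C(C)C)[C@@H]3OC(C)(C)O[C@H]13 | intermediate
26 | dibromomethane | BrCBr | starting material
27 | 8-methylidene-9α,10α-O-isopropylidene derivative (acetonide of the target) | C=C1C[C@H](OC(=O)CC(C)C)[C@@H]2[C@](C)(CC[C@@]2(O)C(C)C)[C@@H]3OC(C)(C)O[C@H]13 | intermediate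
28 | CNP0204264.1, 4β,9α,10α-trihydroxy-4α-isopropyl-1β-methyl-8-methylidene-5α-H-bicyclo[5.3.0]decan-6α-yl 3-methylbutanoate | C=C1C[C@H](OC(=O)CC(C)C)[C@@H]2[C@](C)(CC[C@@]2(O)C(C)C)[C@H](O)[C@@H]1O | target

**Totals and risks**

Total step count: 19. Longest linear sequence: 19 steps (1 to 28; the route is fully linear).

The three steps most likely to fail:

Step 8. The alkenylchromium may add too slowly to the hindered dialkyl ketone, so that protodeiodination takes over, or the two faces of the ketone may not be told apart well enough. The fallback sets out from alkenyl iodide Weinreb amide 10. Iodine–lithium exchange (t-BuLi, THF, −78 °C) gives an alkenyllithium that closes onto the amide (Parham-type anionic cyclisation) to the bicyclic C4 enone F1. 1,2-Addition of the isopropylcerium reagent (iPrMgCl, CeCl3, THF, −78 °C) from the open α face, opposite the pseudo-axial C1 methyl, then gives the same tertiary alcohol, and the route is rejoined at 13.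

Step 9. Facial selectivity may be poor, borane attacking the β face as well and giving the cis-fused 5β,6β series. The fallback sets out from 13, whose crude hydroboration mixture is used. The cis-fused diol F2 is oxidised (Dess–Martin periodinane, CH2Cl2) to the cis-fused 6-ketone F3. C5 is then equilibrated with DBU in toluene to the trans-fused 6-ketone F4, in which the isopropyl group is cis to the small H5 and the hydroxyl can hydrogen-bond to the carbonyl. Evans–Saksena reduction (Me4NBH(OAc)3, AcOH/MeCN, −20 °C), in which the C4 hydroxyl delivers hydride to the β face of the C6 carbonyl, returns the 6α-alcohol, and the route is rejoined at 15. Any 15 in the mixture is oxidised to F4 directly and converges.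

Step 14. Hydrazone formation at the neopentyl C10 carbonyl may be slow, so that hydrazine opens the epoxide or attacks the ester before the fragmentation sets in. The fallback sets out from epoxy ketone 21. Luche reduction (NaBH4, CeCl3·7H2O, MeOH, −78 °C) gives the epoxy alcohol F5 (C10 configuration immaterial, drawn α). It is converted with 1,1'-thiocarbonyldiimidazole (toluene, 80 °C) into the imidazolyl thiocarbonate F6. Radical fragmentation (Bu3SnH, azobisisobutyronitrile, toluene, 90 °C) generates the C10 radical, which opens the epoxide to the C8 alkoxyl radical; hydrogen transfer then gives the allylic alcohol, and the route is rejoined at 22.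

Further compounds
F1 | step 8 | 10α-(tert-butyldimethylsilyloxy)-1β-methylbicyclo[5.3.0]dec-5-en-4-one | C1CC=C2[C@](C)(CCC2=O)[C@H](O[Si](C)(C)C(C)(C)C)C1
F2 | step 9 | cis-fused 5β-H 4β,6β-diol, C5/C6 epimer of 15 | C1C[C@@H](O)[C@H]2[C@](C)(CC[C@@]2(O)C(C)C)[C@H](O[Si](C)(C)C(C)(C)C)C1
F3 | step 9 | cis-fused 5β-H 4β-hydroxy-6-ketone | C1CC(=O)[C@H]2[C@](C)(CC[C@@]2(O)C(C)C)[C@H](O[Si](C)(C)C(C)(C)C)C1
F4 | step 9 | trans-fused 5α-H 4β-hydroxy-6-ketone | C1CC(=O)[C@@H]2[C@](C)(CC[C@@]2(O)C(C)C)[C@H](O[Si](C)(C)C(C)(C)C)C1
F5 | step 14 | 8α,9α-epoxy-4β,10α-diol 6α-(3-methylbutanoate) | [C@@H]13C[C@H](OC(=O)CC(C)C)[C@@H]2[C@](C)(CC[C@@]2(O)C(C)C)[C@H](O)[C@@H]1O3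
F6 | step 14 | 10-O-(imidazol-1-ylthiocarbonyl) derivative of F5 | [C@@H]13C[C@H](OC(=O)CC(C)C)[C@@H]2[C@](C)(CC[C@@]2(O)C(C)C)[C@H](OC(=S)n4ccnc4)[C@@H]1O3
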